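**Retrosynthetic overview**
- Sacidumlignan A ⇒ open-chain gem-diaryl carbinol acetal Ar2C(OH)–CH(Me)–CH(Me)–CH(OCH2CH2O), where Ar is MOM-protected syringyl. One acid operation makes the C4–C4a Friedel–Crafts bond, removes water and glycol, and cleaves both MOM groups.
- Carbinol ⇒ two identical aryllithiums plus one γ-acetal ester. Both C1–aryl bonds form in one flask, and because the aryl groups are identical, either one can become ring A.
- γ-Acetal ester (1,4-dioxygenated) ⇒ C3–C4 bond between the masked formyl carbon of 1,3-dioxolane (a d1 synthon, delivered as the nucleophilic dioxolan-2-yl radical) and the β-carbon of methyl tiglate. This is the key step.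
- Ring order: both benzenoid rings are bought. The only ring made is the C1–C4 carbocycle (ring B), and it is formed last.

Assumption: the SMILES has no stereocentre and the pendant ring is symmetric about the biaryl axis (no atropisomers), so the target is achiral and no absolute stereocontrol is needed.

**Route**

Step 1
Reactants: 1 methyl tiglate (methyl (E)-2-methylbut-2-enoate); 2 1,3-dioxolane (also co-solvent)
Product: 5 methyl 3-(1,3-dioxolan-2-yl)-2-methylbutanoate (racemic syn/anti mixture), via 1,3-dioxolan-2-yl radical 3 (not isolated), via tertiary ester radical 4 (not isolated)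
Conditions: (n-Bu4N)4W10O32 (2 mol %), 2/MeCN 1:1, 390 nm LED, N2, 25 °C, 36 h
Reagents that add atoms: none
Why: In this photocatalytic hydrogen-atom-transfer Giese addition (radical Stetter type), excited decatungstate abstracts the hydridic C2–H of dioxolane, the resulting nucleophilic masked-formyl radical (the one-electron form of a formyl-anion equivalent) attacks the electrophilic β-carbon of the enoate in a polarity-matched step, and the hindered electrophilic radical 4 is quenched by back hydrogen transfer rather than by telomerisation; the two new stereocentres form unselectively, which does not matter because both carbons become sp2 in step 4.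

Step 2
Reactants: 6 4-bromo-2,6-dimethoxyphenol
Product: 8 5-bromo-1,3-dimethoxy-2-(methoxymethoxy)benzene, via sodium phenoxide 7 (not isolated)
Conditions: NaH, THF–DMF 4:1, 0 °C; then MOMCl, 0 °C → rt
Reagents that add atoms: chloromethyl methyl ether (MOMCl), COCCl
Why: This Williamson-type O-alkylation works because the very reactive α-chloro ether alkylates even the flanked phenoxide, and the resulting acetal ether tolerates aryllithium chemistry and is cleaved by the acid of step 4; no stereocentre is formed.

Step 3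
Reactants: 8 5-bromo-1,3-dimethoxy-2-(methoxymethoxy)benzene (2.4 equiv); 5 methyl 3-(1,3-dioxolan-2-yl)-2-methylbutanoate (1.0 equiv)
Product: 11 1,1-bis[3,5-dimethoxy-4-(methoxymethoxy)phenyl]-3-(1,3-dioxolan-2-yl)-2-methylbutan-1-ol (racemic diastereomer mixture), via aryllithium 9 (not isolated), via aryl ketone 10 (not isolated)
Conditions: n-BuLi, THF, −78 °C, 30 min; then 5, −78 → 0 °C; then H2O (neutral work-up)
Reagents that add atoms: none
Why: Bromine–lithium exchange outruns any MOM-directed ortho-lithiation at −78 °C, and the aryllithium then adds twice to the ester (addition–elimination to 10 followed by 1,2-addition, the classical tertiary-carbinol synthesis) while the dioxolane and MOM acetals are inert; the new carbinol carbon bears two identical aryl groups and so is not a stereocentre.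

Step 4
Reactants: 11 1,1-bis[3,5-dimethoxy-4-(methoxymethoxy)phenyl]-3-(1,3-dioxolan-2-yl)-2-methylbutan-1-ol
Product: 15 sacidumlignan A, via diarylalkene acetal 12 (not isolated), via dihydronaphthyl hydroxyethyl ether 13 (not isolated), via bis-MOM naphthalene 14 (not isolated)
Conditions: HCl (3 M in MeOH), Ar, 0 → 60 °C, 6 h
Reagents that add atoms: none
Why: In this Friedel–Crafts aromatic cyclodehydration cascade, the doubly p-alkoxybenzylic carbinol loses water by E1, the dioxolane opens to an oxocarbenium ion that the ortho carbon (para to one OMe) of the cis aryl ring attacks to close the six-membered ring, benzylic loss of ethylene glycol aromatises irreversibly, and the same methanolic acid transacetalises both MOM groups to volatile dimethoxymethane; both sp3 stereocentres disappear, and because the two aryl groups and their ortho positions are equivalent, only the 5,7-dimethoxy-6-hydroxy regioisomer can form.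

**Compound list**
1 | methyl tiglate, methyl (E)-2-methylbut-2-enoate | C/C=C(\C)C(=O)OC | starting material
2 | 1,3-dioxolane | C1COCO1 | starting material
3 | 1,3-dioxolan-2-yl radical | [CH]1OCCO1 | intermediate
4 | 3-(1,3-dioxolan-2-yl)-1-methoxy-2-methyl-1-oxobutan-2-yl radical | COC(=O)[C](C)C(C)C1OCCO1 | intermediate
5 | methyl 3-(1,3-dioxolan-2-yl)-2-methylbutanoate (racemic syn/anti mixture) | COC(=O)C(C)C(C)C1OCCO1 | intermediate
6 | 4-bromo-2,6-dimethoxyphenol | COc1cc(Br)cc(OC)c1O | starting material
7 | sodium 4-bromo-2,6-dimethoxyphenoxide | [Na+].[O-]c1c(OC)cc(Br)cc1OC | intermediate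
8 | 5-bromo-1,3-dimethoxy-2-(methoxymethoxy)benzene | COCOc1c(OC)cc(Br)cc1OC | intermediate
9 | [3,5-dimethoxy-4-(methoxymethoxy)phenyl]lithium | [Li]c1cc(OC)c(OCOC)c(OC)c1 | intermediate
10 | 1-[3,5-dimethoxy-4-(methoxymethoxy)phenyl]-3-(1,3-dioxolan-2-yl)-2-methylbutan-1-one (diastereomer mixture) | CC(C1OCCO1)C(C)C(=O)c1cc(OC)c(OCOC)c(OC)c1 | intermediate
11 | 1,1-bis[3,5-dimethoxy-4-(methoxymethoxy)phenyl]-3-(1,3-dioxolan-2-yl)-2-methylbutan-1-ol (racemic diastereomer mixture) | CC(C1OCCO1)C(C)C(O)(c1cc(OC)c(OCOC)c(OC)c1)c1cc(OC)c(OCOC)c(OC)c1 | intermediate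
12 | 2-{4,4-bis[3,5-dimethoxy-4-(methoxymethoxy)phenyl]-3-methylbut-3-en-2-yl}-1,3-dioxolane (racemic) | CC(C1OCCO1)C(C)=C(c1cc(OC)c(OCOC)c(OC)c1)c1cc(OC)c(OCOC)c(OC)c1 | intermediate
13 | 2-({4-[3,5-dimethoxy-4-(methoxymethoxy)phenyl]-6,8-dimethoxy-7-(methoxymethoxy)-2,3-dimethyl-1,2-dihydronaphthalen-1-yl}oxy)ethanol (diastereomer mixture) | CC1C(OCCO)c2c(OC)c(OCOC)c(OC)cc2C(c2cc(OC)c(OCOC)c(OC)c2)=C1C | intermediate
14 | 1-[3,5-dimethoxy-4-(methoxymethoxy)phenyl]-5,7-dimethoxy-6-(methoxymethoxy)-2,3-dimethylnaphthalene | COCOc1c(OC)cc(-c2c(C)c(C)cc3c(OC)c(OCOC)c(OC)cc23)cc1OC | intermediate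
15 | sacidumlignan A, 4-(6-hydroxy-5,7-dimethoxy-2,3-dimethylnaphthalen-1-yl)-2,6-dimethoxyphenol (achiral) | COc1cc(-c2c(C)c(C)cc3c(OC)c(O)c(OC)cc23)cc(OC)c1O | target

**Totals**
- Total step count: 4.
- Longest linear sequence: 3 steps (1 → 5 → 11 → 15, or 6 → 8 → 11 → 15).

**Three steps most likely to fail**

Step 1. The β-methyl group slows radical addition to the trisubstituted enoate by roughly two orders of magnitude compared with an acrylate, and some dioxolan-4-yl regioisomer is expected. The fallback makes the same C3–C4 bond by closed-shell chemistry, with a nitronate as the formyl-anion equivalent. It sets out from 1. DBU-promoted Michael addition of nitromethane (neat MeNO2, 60 °C) gives methyl 2,3-dimethyl-4-nitrobutanoate F1. NaOMe in MeOH converts this into the sodium nitronate of methyl 2,3-dimethyl-4-nitrobutanoate F2. Running F2 into cold H2SO4–MeOH (Nef solvolysis) gives methyl 4,4-dimethoxy-2,3-dimethylbutanoate F3. F3 replaces 5 in step 3 and gives 1,1-bis[3,5-dimethoxy-4-(methoxymethoxy)phenyl]-4,4-dimethoxy-2,3-dimethylbutan-1-ol F4. Under the conditions of step 4, F4 comes back to the route at 14 and goes on to 15.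

Step 3. Aryllithium 9 may enolise ester 5 or the hindered, electron-rich ketone 10 instead of adding to it. The fallback delivers one aryl group at a time, the second from a non-basic organocerium reagent. It sets out from 5. MeNH(OMe)·HCl with i-PrMgCl (THF, −20 °C) gives the Weinreb amide 3-(1,3-dioxolan-2-yl)-N-methoxy-N,2-dimethylbutanamide F5. One equivalent of 9 converts F5 into ketone 10, which is now isolated. A second portion of 9 is transmetalated with anhydrous CeCl3 to dichloro[3,5-dimethoxy-4-(methoxymethoxy)phenyl]cerium F6. F6 adds to 10 at −78 °C and comes back to the route at 11.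

Step 4. Cation-derived oligomers, or capture of the MOM-derived one-carbon electrophile by the very electron-rich rings, may erode the combined benzannulation and deprotection. The fallback changes the protecting-group logic: the ring is built under anhydrous, non-nucleophilic acid and the phenols are released afterwards by hydrogenolysis. It sets out from 6. BnBr and K2CO3 (DMF, rt) give 2-(benzyloxy)-5-bromo-1,3-dimethoxybenzene F7. n-BuLi (THF, −78 °C) gives [4-(benzyloxy)-3,5-dimethoxyphenyl]lithium F8. Two equivalents of F8 add to 5 to give 1,1-bis[4-(benzyloxy)-3,5-dimethoxyphenyl]-3-(1,3-dioxolan-2-yl)-2-methylbutan-1-ol F9. Catalytic p-TsOH in CH2Cl2 (rt) closes and aromatises ring B to give O,O'-dibenzylsacidumlignan A F10. H2 over Pd/C (EtOAc–MeOH) comes back to the route at 15.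

**Further compounds**
F1 | step 1 | methyl 2,3-dimethyl-4-nitrobutanoate (diastereomer mixture) | COC(=O)C(C)C(C)C[N+](=O)[O-]
F2 | step 1 | sodium nitronate of methyl 2,3-dimethyl-4-nitrobutanoate | COC(=O)C(C)C(C)C=[N+]([O-])[O-].[Na+]
F3 | step 1 | methyl 4,4-dimethoxy-2,3-dimethylbutanoate (diastereomer mixture) | COC(=O)C(C)C(C)C(OC)OC
F4 | step 1 | 1,1-bis[3,5-dimethoxy-4-(methoxymethoxy)phenyl]-4,4-dimethoxy-2,3-dimethylbutan-1-ol (diastereomer mixture) | COC(OC)C(C)C(C)C(O)(c1cc(OC)c(OCOC)c(OC)c1)c1cc(OC)c(OCOC)c(OC)c1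
F5 | step 3 | 3-(1,3-dioxolan-2-yl)-N-methoxy-N,2-dimethylbutanamide (diastereomer mixture) | CON(C)C(=O)C(C)C(C)C1OCCO1
F6 | step 3 | dichloro[3,5-dimethoxy-4-(methoxymethoxy)phenyl]cerium | Cl[Ce](Cl)c1cc(OC)c(OCOC)c(OC)c1
F7 | step 4 | 2-(benzyloxy)-5-bromo-1,3-dimethoxybenzene | COc1cc(Br)cc(OC)c1OCc1ccccc1
F8 | step 4 | [4-(benzyloxy)-3,5-dimethoxyphenyl]lithium | [Li]c1cc(OC)c(OCc2ccccc2)c(OC)c1
F9 | step 4 | 1,1-bis[4-(benzyloxy)-3,5-dimethoxyphenyl]-3-(1,3-dioxolan-2-yl)-2-methylbutan-1-ol (diastereomer mixture) | CC(C1OCCO1)C(C)C(O)(c1cc(OC)c(OCc2ccccc2)c(OC)c1)c1cc(OC)c(OCc2ccccc2)c(OC)c1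
F10 | step 4 | O,O'-dibenzylsacidumlignan A, 6-(benzyloxy)-1-[4-(benzyloxy)-3,5-dimethoxyphenyl]-5,7-dimethoxy-2,3-dimethylnaphthalene | COc1cc(-c2c(C)c(C)cc3c(OC)c(OCc4ccccc4)c(OC)cc23)cc(OC)c1OCc1ccccc1
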